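Moles of Z per litre were my currency for this flask, and I kept them as a ledger.

all flasks: G 0.50 M; X 0.50 M; J 2.7 mM
- north-west: Z 0.30 M; Q 2.5 mM; run made earlier
- south: Z 0.30 M; Q 3.8 mM; run made earlier
- south-west: Z 0.15 M; Q 5 mM; run made earlier
- flask: Z 0.300 M; Q 5.0 mM

| run | time / min | D / % | G / % |
|---|---|---|---|
| north-west | 3.00 | 19.2 | 30.0 |
| north-west | 8.00 | 24.9 | 25.1 |
| north-west | 15.0 | 25.6 | 23.9 |
| north-west | 25.0 | 26.2 | 23.7 |
| south | 2.00 | 20.1 | 30.1 |
| south | 4.00 | 24.5 | 26.1 |
| south | 10.0 | 26.9 | 23.6 |
| south | 25.0 | 27.4 | 22.9 |
| south-west | 6.00 | 13.6 | 36.4 |
| south-west | 12.0 | 14.0 | 36.2 |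
| south-west | 20.0 | 14.1 | 35.9 |
| south-west | 25.0 | 14.1 | 35.9 |

(standard deviation of a reading: 0.3 percentage points)

- Q is single-handed; G and X are mirror images of each other, charged as a racemate, each of them at the stated concentration

1. apparent order in Z when 20 % of the G and X together are converted (percent change of the rate of making D for one percent more Z charged)
2. apparent order in Q when 20 % of the G and X together are converted (percent change of the rate of making D for one percent more Q charged)
3. factor on the rate of making D when 20 % of the G and X together are converted if Z is charged twice over

The earlier runs opened the accounts. I booked one Z for each G turned into D, and Z looked like the limiting reagent: at its last reading the south-west run held 0.141 M of D against 0.15 M of Z charged. A second entry had no reading of its own. The last north-west reading left a gap of 0.0380 M between Z charged and D made, and the south run, with more Q, left a smaller one of 0.0260 M. Q took no entry, being the catalyst. The south run reached about the north-west level in a time shorter by a factor of 1.50, with Q higher by 1.52, so I put the order in Q at about one.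

For the flask, the bill at 20 % conversion was 0.200 M, which left a balance of 0.100 M. That balance as a share of the charge is the fraction of Z left, here 33.3 %. Extra charge lands wholly on the balance while the bill stands, so for a rate first order in Z, the apparent order is the reciprocal of this fraction, 3.00. Doubling the charge gave a balance of 0.400 M, a factor of 4.00. Any Z booked to the gap comes off the balance and raises both figures.

The forecast, which held “the true Z order is about 1–1.3”, gave 3.2, 1.05 and 4.5, above my figures for Z.

The flask gave 3.4 for the order in Z, 1.2 for the order in Q and 4.46 for the doubling.

    Z + Q + G → Q + D (k = 7.50 L² mol⁻² s⁻¹)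
    Z + Q + X → Q + Jo (k = 0.200 L² mol⁻² s⁻¹)
    Q + J ⇌ QJ (K = 740 L mol⁻¹, k = 0.310 L mol⁻¹ s⁻¹)
    Z → E (k = 6.40 × 10⁻⁴ s⁻¹)

At 0.677 min in the flask, Z went into D 21 times as fast as into E. Adding that share to the bill cut the balance to 0.0903 M, and the reciprocal of the fraction left became 3.32. Reckoned on the bill of 20 % conversion, the fraction left in the south-west run came to −33.3 %, below zero, and the D of that run read 14.1 % at 25.0 min.

The runs come from a simulation for an exercise; scatter was added.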